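## Structural features

The target is a biflavonoid made of a (2S)-flavanone of the naringenin type (ring A: the 5,7-dihydroxylated benzo ring; ring C: the dihydropyranone; ring B: the 4'-hydroxyphenyl group on C2) and a flavone of the apigenin type, joined by one aryl–aryl bond between C3' of ring B and C6'' of the flavone. The only stereocentre is C2 (S). It is benzylic to ring B, bonded to O1 and β to the C4 carbonyl, and it has no stereogenic neighbour. The C3'–C6'' axis is flanked by three oxygen substituents (O4', O5'', O7''), which makes the bond hard to form, but with groups this small it is not a stable stereogenic element. The fragile points are C2, which is lost by retro-oxa-Michael opening to the 2'-hydroxychalcone under base or hot acid (helped by the para-oxygen of ring B), the six oxidisable phenols (two chelated to C4=O and C4''=O), and the reducible C2''=C3'' bond and C4 ketone. The real difficulties are to create C2 late with absolute control under neutral conditions, to make the hindered 3',6''-biaryl bond at C6'' and not at C8'', and to keep six phenols apart. The key step exploits that, with ring C opened between C2 and C3, C2 is the methylene of an O1–CH2–ring B ether. Its two enantiotopic hydrogens are activated by O1 and by the para-oxygenated ring B and lie in a 1,6-relationship to C3, so a carbene at C3 on the acyl group of ring A can insert into one of them, forming C2–C3, closing ring C and setting C2 in one operation.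

## Logic of the disconnections

**17 back to 15 (through 16).** Four O–CH2Ph bonds (O4', O5'', O7'', O4''') and two O–Si bonds (O5, O7) are cut. Silicon is placed on ring A because the oxygen ortho to the acyl group must not offer the carbene a second O–CH2–aryl unit; benzyl covers the remaining phenols because it survives every earlier step. The gain is a non-polar, fully masked compound 15. The demand is that both removals run without base strong enough to open ring C; buffered fluoride (no hydrogen fluoride reagent) and neutral hydrogenolysis are chosen, and the hydrogenolysis must stop before the C2''=C3'' bond or the benzylic C2–O1 bond is touched.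

**15 back to 14.** The C2–C3 bond is cut. This removes ring C and the only stereocentre together and leaves an achiral aryl benzyl ether with a diazoketone on ring A. The forward step must distinguish two enantiotopic hydrogens and must prefer C–H insertion to attack on the lone pair of O1. The precursor is designed for this: a para-benzyloxy group on ring B raises the hydridic character of C2–H, and the other ortho oxygen carries a triisopropylsilyl group, which has no oxygen-activated C–H bond within reach, shields its own lone pairs and is too bulky to migrate easily.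

**14 back to 12 (through 13).** The C3=N2 unit is cut back to the methyl group of an aryl methyl ketone. This avoids diazomethane and an acid chloride on a hexa-oxygenated substrate, and 12 has a single enolisable position. The demand is clean mono-trifluoroacetylation of the lithium enolate at low temperature, so that the ortho silyl group does not move to the enolate oxygen, and a diazo donor of low hazard (an arenesulfonyl azide carrying an acetamido group).

**12 back to 9 and 11.** The O1–CH2 bond is cut. This is the most convergent cut, since it divides the molecule into ring A and the biaryl half. The demand is an etherification of a hydrogen-bonded ortho-acyl phenol that is neutral enough to leave two aryl silyl ethers in place; dehydrative coupling with a primary benzylic alcohol meets it.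

**11 back to 10.** Two O–Si bonds are cut. The forward step must silylate two of three phenols; the third is held back by its hydrogen bond to the carbonyl and by the bulk of the silyl chloride.

**9 back to 8, then to 4 and 7.** The benzylic C–H bond from hydride is cut first (alcohol to aldehyde), then the C3'–C6'' biaryl bond. The aldehyde is the natural handle on ring B because it is present in commercial 5 and tolerates borylation and coupling. Cutting the biaryl bond gives two halves of similar size that are each three or fewer steps from commercial materials. The demand is a palladium-catalysed coupling that builds a biaryl with three ortho substituents.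

**7 back to 6 and 5.** The C–B bond and the O–benzyl bond are cut. The boron is placed on the less hindered partner, whose boronate is not flanked by two ortho oxygens and so is less prone to protodeboronation.

**4 back to 3, 2 and 1.** The O5''–benzyl bond, the C6''–I bond and the O7''/O4'''–benzyl bonds are cut in that order. The chelated 5''-hydroxyl is left free until the iodine is in place, because it steers the electrophile to its ortho position C6''. The demand is regioselective mono-iodination without toxic heavy-metal salts.

## Other disconnections considered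

**Alternative 1:** The cut runs through ring B (C2'–C3' and C4'–C5'), so ring B is grown on the flavone and not brought in as an arene. In the forward step the bis(trimethylsilyl) ketene acetal A1 would add with its nucleophilic carbon to C6 of methyl coumalate A2 and close onto C3; loss of CO2 from the bridged lactone and of trimethylsilanol would aromatise to the 4-hydroxy-3-arylbenzoate A3.
- In its favour: the congested biaryl bond starts as an unhindered sp3 C–C bond, the pattern on ring B is fixed by the polarity of the partners, the reaction is thermal and metal-free, and the 4'-phenol emerges free.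
- Against it here: a two-carbon acid side chain must first be attached regioselectively at C6'' of the apigenin, which costs several steps. The ketene acetal must be made with strong base beside the flavone enone, and the addition may stop at the Michael stage. A3 still needs ester reduction in the presence of the flavone carbonyl and O-benzylation to reach 9, and nothing is done for C2.
- Comparison: on structure both plans meet at 9. On mechanism the alternative is the better in one respect, since forming the axis by ring synthesis is insensitive to ortho substituents, whereas step 6 is one of the less certain steps. On regiocontrol of ring B it is the equal. On step economy it is worse, by an estimated four to five steps to 9, and it saves none of the steps from 9 to 17.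

**Alternative 2:** The cut runs through ring A'' of the flavone (C5''–C6'', C7''–C8'', C4a''–C5''). In the forward step Wolff rearrangement of the pyranonyl diazoketone A4 would give a ketene conjugated to the pyranone double bond. [2+2] addition of the siloxyalkyne A5 (aryl-bearing alkyne carbon to the ketene carbonyl carbon), 4π opening of the cyclobutenone and 6π closure onto the pyranone carbon would give the 5''-hydroxy-7''-silyloxyflavone A6 with the ring B aryl group at C6''.
- In its favour: the position of the aryl group is fixed by construction, so no choice between C6'' and C8'' arises. The axis forms during ring synthesis, the oxygens of ring A'' come out differentiated, and the aldehyde is carried as a dioxolane.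
- Against it here: both partners are multistep and sensitive (an ynol silyl ether and a second diazoketone). The 4-pyranone chromophore is itself photoreactive, so the Wolff step would have to be thermal or sensitised. A6 needs protecting-group exchange and acetal hydrolysis to reach 8, and C2 is again untouched.
- Comparison: the alternative is the better on regiochemical certainty at C6'' (the chosen route relies on the directed iodination of step 2) and on avoiding the hindered coupling. It is the equal in convergence. It is worse on step count, on the number of hazardous diazo intermediates and on reagent robustness.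

**Alternative 3:** The cut is O1–C2. In the forward step the alkylidene β-keto ester A7 would close by 6-endo oxa-Michael addition under a quinidine- or quinine-derived bifunctional thiourea (the pseudoenantiomer that furnishes 2S): the thiourea binds the 1,3-dicarbonyl unit and the quinuclidine nitrogen guides the phenol to one face of the benzylidene carbon, giving the trans keto ester A8. Acid-promoted loss of the tert-butyl ester and CO2 from A8 and one hydrogenolysis would end at 17.
- In its favour: this reaction type is established for 2-arylchromanones with high enantioselectivity. It needs no metal carbene, no diazo compound and no silyl groups, so all six phenols can be benzyl ethers that fall in one final step.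
- Against it here: the addition is reversible, and this target has both features that slow the forward reaction and ease the reverse one, namely an electron-rich para-alkoxy ring B and an alkoxy group ortho to the ketone on ring A. Decarboxylation needs acid and heat after C2 is set, which is where erosion of enantiopurity by ring opening is to be feared. The β-keto ester must also be made on a ring A ketone carrying a free phenol.
- Comparison: the alternative is the better plan on step economy (about two steps fewer from 8, one deprotection instead of two) and on precedent for enantiocontrol. On structure it is the equal, since both plans create only ring C and C2. On mechanism the chosen plan has the advantage that its stereodefining step forms a C–C bond irreversibly under neutral conditions with no acidic or thermal step after it; its weakness is the competition with ylide chemistry and the unproven enantiocontrol for a terminal diazoketone.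

Key step: step 11

Assumption: the enantiomer of Rh2(PTTL)4 that delivers the 2S product is chosen by trial.

Assumption: the C3'–C6'' axis is taken to rotate freely at room temperature in the target, so no axial configuration has to be controlled.

In the names below, "tri-O-benzylapigenin-6-yl" stands for 5,7-bis(benzyloxy)-2-[4-(benzyloxy)phenyl]-4-oxo-4H-chromen-6-yl.

## Route

Step 1
Reactants: 1 apigenin (5,7-dihydroxy-2-(4-hydroxyphenyl)-4H-chromen-4-one)
Product: 2 7-(benzyloxy)-2-[4-(benzyloxy)phenyl]-5-hydroxy-4H-chromen-4-one
Conditions: BnBr (2.2 equiv), K2CO3, DMF, rt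
Reagents that add atoms: benzyl bromide, BrCc1ccccc1
Why: Williamson etherification; the 7- and 4'-hydroxyls are the acidic, unhindered phenols, while the 5-hydroxyl is held in a hydrogen bond to C4=O and should stay free at room temperature.

Step 2
Reactants: 2 7-(benzyloxy)-2-[4-(benzyloxy)phenyl]-5-hydroxy-4H-chromen-4-one
Product: 3 7-(benzyloxy)-2-[4-(benzyloxy)phenyl]-5-hydroxy-6-iodo-4H-chromen-4-one
Conditions: BnMe3N+ ICl2− (1.1 equiv), CaCO3, CH2Cl2–MeOH, rt
Reagents that add atoms: benzyltrimethylammonium dichloroiodate, C[N+](C)(C)Cc1ccccc1.Cl[I-]Cl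
Why: Electrophilic aromatic iodination; the free chelated 5-hydroxyl directs to its ortho position C6, as is typical of 5-hydroxy-7-alkoxyflavones with this reagent, and the 4-benzyloxyphenyl ring is far less activated. CaCO3 takes up the HCl, so the benzyl ethers are safe and no thallium salt is needed.

Step 3
Reactants: 3 7-(benzyloxy)-2-[4-(benzyloxy)phenyl]-5-hydroxy-6-iodo-4H-chromen-4-one
Product: 4 5,7-bis(benzyloxy)-2-[4-(benzyloxy)phenyl]-6-iodo-4H-chromen-4-one
Conditions: BnBr, K2CO3, Bu4NI (cat.), DMF, 70 °C
Reagents that add atoms: benzyl bromide, BrCc1ccccc1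
Why: Williamson etherification of the chelated, iodine-flanked phenol, which needs heat; it masks the last apigenin phenol before the Mitsunobu, enolate and carbene steps.

Step 4
Reactants: 5 3-bromo-4-hydroxybenzaldehyde
Product: 6 4-(benzyloxy)-3-bromobenzaldehyde
Conditions: BnBr, K2CO3, DMF, rt
Reagents that add atoms: benzyl bromide, BrCc1ccccc1
Why: Williamson etherification of an acidic para-formyl phenol; the benzyl ether will later be the para donor that activates C2–H.

Step 5
Reactants: 6 4-(benzyloxy)-3-bromobenzaldehyde
Product: 7 4-(benzyloxy)-3-(4,4,5,5-tetramethyl-1,3,2-dioxaborolan-2-yl)benzaldehyde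
Conditions: B2pin2, PdCl2(dppf) (3 mol %), KOAc, DMSO, 80 °C
Reagents that add atoms: bis(pinacolato)diboron, CC1(C)OB(OC1(C)C)B1OC(C)(C)C(C)(C)O1
Why: Miyaura borylation of an aryl bromide; the aldehyde and benzyl ether are tolerated, and acetate is too weak a base to start a Suzuki homocoupling.

Step 6
Reactants: 4 5,7-bis(benzyloxy)-2-[4-(benzyloxy)phenyl]-6-iodo-4H-chromen-4-one; 7 4-(benzyloxy)-3-(4,4,5,5-tetramethyl-1,3,2-dioxaborolan-2-yl)benzaldehyde
Product: 8 4-(benzyloxy)-3-(tri-O-benzylapigenin-6-yl)benzaldehyde
Conditions: Pd(OAc)2 (5 mol %), SPhos (10 mol %), K3PO4, toluene–H2O, 90 °C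
Reagents that add atoms: none
Why: Suzuki–Miyaura coupling; the aryl iodide adds readily to zerovalent palladium, and a bulky electron-rich biarylphosphine is the standard answer to a biaryl with three ortho substituents. The non-enolisable aldehyde survives aqueous phosphate.

Step 7
Reactants: 8 4-(benzyloxy)-3-(tri-O-benzylapigenin-6-yl)benzaldehyde
Product: 9 5,7-bis(benzyloxy)-6-[2-(benzyloxy)-5-(hydroxymethyl)phenyl]-2-[4-(benzyloxy)phenyl]-4H-chromen-4-one
Conditions: NaBH4, THF–MeOH, 0 °C
Reagents that add atoms: none
Why: Borohydride reduction; the aldehyde should be reduced far faster at 0 °C than the vinylogous-ester carbonyl of the flavone.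

Step 8
Reactants: 10 2',4',6'-trihydroxyacetophenone (1-(2,4,6-trihydroxyphenyl)ethanone)
Product: 11 1-[2-hydroxy-4,6-bis(triisopropylsilyloxy)phenyl]ethanone
Conditions: TIPSCl (2.1 equiv), imidazole, DMF, 0 °C to rt
Reagents that add atoms: chlorotriisopropylsilane, CC(C)[Si](Cl)(C(C)C)C(C)C
Why: Silylation of phenols; the para hydroxyl reacts first and one ortho hydroxyl second, after which the last hydroxyl is locked in a hydrogen bond to the carbonyl and is too hindered for a third bulky silyl group.

Step 9
Reactants: 9 5,7-bis(benzyloxy)-6-[2-(benzyloxy)-5-(hydroxymethyl)phenyl]-2-[4-(benzyloxy)phenyl]-4H-chromen-4-one; 11 1-[2-hydroxy-4,6-bis(triisopropylsilyloxy)phenyl]ethanone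
Product: 12 1-[2-{[4-(benzyloxy)-3-(tri-O-benzylapigenin-6-yl)phenyl]methoxy}-4,6-bis(triisopropylsilyloxy)phenyl]ethanone
Conditions: PPh3, DIAD, THF, 0 °C to rt
Reagents that add atoms: none
Why: Mitsunobu etherification; the ortho-acyl phenol is acidic enough to protonate the betaine and displaces the oxyphosphonium group of the primary benzylic alcohol. The medium stays neutral, so the aryl silyl ethers are untouched.

Step 10
Reactants: 12 1-[2-{[4-(benzyloxy)-3-(tri-O-benzylapigenin-6-yl)phenyl]methoxy}-4,6-bis(triisopropylsilyloxy)phenyl]ethanone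
Product: 14 2-diazo-1-[2-{[4-(benzyloxy)-3-(tri-O-benzylapigenin-6-yl)phenyl]methoxy}-4,6-bis(triisopropylsilyloxy)phenyl]ethanone, via trifluoroacetyl diketone 13 (not isolated)
Conditions: LiN(SiMe3)2 (1.1 equiv), THF, −78 °C; CF3CO2CH2CF3, −78 °C; cold dilute HCl wash; then 4-AcNHC6H4SO2N3, Et3N, H2O (1 equiv), MeCN, rt
Reagents that add atoms: 4-acetamidobenzenesulfonyl azide, CC(=O)Nc1ccc(cc1)S(=O)(=O)N=[N+]=[N-] (the two diazo nitrogens of 14); 2,2,2-trifluoroethyl trifluoroacetate, O=C(OCC(F)(F)F)C(F)(F)F (the CF3CO group, carried by 13 only)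
Why: Claisen-type trifluoroacetylation of the kinetic lithium enolate, then detrifluoroacetylative (Regitz-type deacylative) diazo transfer, in which the triazoline from the diketone enolate and the azide fragments to the diazoketone and the N-trifluoroacetyl sulfonamide. The methyl group is the only enolisable site, the tetrahedral adduct persists at −78 °C so one equivalent of base suffices, and the low temperature keeps the ortho silyl group on its phenol. Diazomethane is avoided and the acetamido-substituted sulfonyl azide is among the least hazardous diazo donors.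

Step 11
Reactants: 14 2-diazo-1-[2-{[4-(benzyloxy)-3-(tri-O-benzylapigenin-6-yl)phenyl]methoxy}-4,6-bis(triisopropylsilyloxy)phenyl]ethanone
Product: 15 (2S)-2-[4-(benzyloxy)-3-(tri-O-benzylapigenin-6-yl)phenyl]-5,7-bis(triisopropylsilyloxy)-2,3-dihydro-4H-chromen-4-one
Conditions: Rh2(PTTL)4 (1 mol %), toluene, 0 °C, slow addition of 14
Reagents that add atoms: none
Why: The diazo carbon of 14 binds an axial site of Rh2(PTTL)4 (dirhodium tetrakis[N-phthaloyl-tert-leucinate]), dinitrogen leaves and an electrophilic carbene bound to divalent rhodium is formed at C3. The carbene carbon then engages one C2–H bond of the O1–CH2–ring B ether in a concerted but asynchronous three-centre transition state, in which hydride character moves from C2 to C3 while the C2–C3 bond forms and the catalyst is released. The closest known reaction type is the intramolecular C–H insertion of 2-alkoxyaryl diazoketones to chroman-4-ones under chiral dirhodium carboxylates. Ring C closes as a six-membered ring by 1,6-insertion of C3 into the C–H bond on the sixth atom, C2; a five-membered closure is excluded because the fifth atom is O1, which bears no hydrogen. The new stereocentre C2 is set by the catalyst alone: the phthalimido walls of the tert-leucinate ligands distinguish the two enantiotopic C2–H bonds by forcing ring B away from the ligand wall, and the catalyst antipode is chosen so that the 2S product results. The step needs insertion to win over attack of the carbene on the lone pair of O1 (five-membered oxonium ylide, then 1,2-shift of the benzylic group) and over any reaction at the other ortho substituent. The substrate secures this because O1 and the para-benzyloxy group of ring B make the C2–H bonds strongly hydridic, because O1 is a weak donor (an aryl ether oxygen conjugated to the acyl-bearing ring A), and because the second ortho oxygen carries a bulky triisopropylsilyl group with no oxygen-activated C–H bond in reach. Slow addition in toluene at 0 °C keeps the carbene concentration low, which suppresses carbene dimerisation and keeps the reaction under catalyst control.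

Step 12
Reactants: 15 (2S)-2-[4-(benzyloxy)-3-(tri-O-benzylapigenin-6-yl)phenyl]-5,7-bis(triisopropylsilyloxy)-2,3-dihydro-4H-chromen-4-one
Product: 16 (2S)-2-[4-(benzyloxy)-3-(tri-O-benzylapigenin-6-yl)phenyl]-5,7-dihydroxy-2,3-dihydro-4H-chromen-4-one
Conditions: Bu4NF, AcOH (1:1, 2.5 equiv each), THF, 0 °C
Reagents that add atoms: none
Why: Fluoride cleavage of aryl silyl ethers; acetic acid protonates the phenoxides as they form, so no base is present to open ring C and C2 keeps its configuration, while the benzyl ethers are inert. No hydrogen fluoride reagent is needed.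

Step 13
Reactants: 16 (2S)-2-[4-(benzyloxy)-3-(tri-O-benzylapigenin-6-yl)phenyl]-5,7-dihydroxy-2,3-dihydro-4H-chromen-4-one
Product: 17 (2S)-2-{4-hydroxy-3-[5,7-dihydroxy-2-(4-hydroxyphenyl)-4-oxo-4H-chromen-6-yl]phenyl}-5,7-dihydroxy-2,3-dihydro-4H-chromen-4-one (target)
Conditions: H2 (1 atm), 10% Pd/C, EtOAc–MeOH, rt, stopped when the benzyl ethers are consumed
Reagents that add atoms: none
Why: Hydrogenolysis of four aryl benzyl ethers under neutral conditions, which leave C2 untouched; the conjugated C2''=C3'' bond and the chelated aryl ketone are expected to be reduced much more slowly than the O-benzyl groups are cleaved.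

## Compound list

1 | apigenin (5,7-dihydroxy-2-(4-hydroxyphenyl)-4H-chromen-4-one) | O=c1cc(-c2ccc(O)cc2)oc2cc(O)cc(O)c12 | starting material
2 | 7-(benzyloxy)-2-[4-(benzyloxy)phenyl]-5-hydroxy-4H-chromen-4-one | O=c1cc(-c2ccc(OCc3ccccc3)cc2)oc2cc(OCc3ccccc3)cc(O)c12 | intermediate
3 | 7-(benzyloxy)-2-[4-(benzyloxy)phenyl]-5-hydroxy-6-iodo-4H-chromen-4-one | O=c1cc(-c2ccc(OCc3ccccc3)cc2)oc2cc(OCc3ccccc3)c(I)c(O)c12 | intermediate
4 | 5,7-bis(benzyloxy)-2-[4-(benzyloxy)phenyl]-6-iodo-4H-chromen-4-one | O=c1cc(-c2ccc(OCc3ccccc3)cc2)oc2cc(OCc3ccccc3)c(I)c(OCc3ccccc3)c12 | intermediate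
5 | 3-bromo-4-hydroxybenzaldehyde | O=Cc1ccc(O)c(Br)c1 | starting material
6 | 4-(benzyloxy)-3-bromobenzaldehyde | O=Cc1ccc(OCc2ccccc2)c(Br)c1 | intermediate
7 | 4-(benzyloxy)-3-(4,4,5,5-tetramethyl-1,3,2-dioxaborolan-2-yl)benzaldehyde | O=Cc1ccc(OCc2ccccc2)c(B2OC(C)(C)C(C)(C)O2)c1 | intermediate
8 | 4-(benzyloxy)-3-{5,7-bis(benzyloxy)-2-[4-(benzyloxy)phenyl]-4-oxo-4H-chromen-6-yl}benzaldehyde | O=Cc1ccc(OCc2ccccc2)c(-c2c(OCc3ccccc3)cc3oc(-c4ccc(OCc5ccccc5)cc4)cc(=O)c3c2OCc2ccccc2)c1 | intermediate
9 | 5,7-bis(benzyloxy)-6-[2-(benzyloxy)-5-(hydroxymethyl)phenyl]-2-[4-(benzyloxy)phenyl]-4H-chromen-4-one | OCc1ccc(OCc2ccccc2)c(-c2c(OCc3ccccc3)cc3oc(-c4ccc(OCc5ccccc5)cc4)cc(=O)c3c2OCc2ccccc2)c1 | intermediate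
10 | 2',4',6'-trihydroxyacetophenone (1-(2,4,6-trihydroxyphenyl)ethanone) | CC(=O)c1c(O)cc(O)cc1O | starting material
11 | 1-[2-hydroxy-4,6-bis(triisopropylsilyloxy)phenyl]ethanone | CC(=O)c1c(O)cc(O[Si](C(C)C)(C(C)C)C(C)C)cc1O[Si](C(C)C)(C(C)C)C(C)C | intermediate
12 | 1-[2-({4-(benzyloxy)-3-[5,7-bis(benzyloxy)-2-(4-benzyloxyphenyl)-4-oxo-4H-chromen-6-yl]phenyl}methoxy)-4,6-bis(triisopropylsilyloxy)phenyl]ethanone | CC(=O)c1c(OCc2ccc(OCc3ccccc3)c(-c3c(OCc4ccccc4)cc4oc(-c5ccc(OCc6ccccc6)cc5)cc(=O)c4c3OCc3ccccc3)c2)cc(O[Si](C(C)C)(C(C)C)C(C)C)cc1O[Si](C(C)C)(C(C)C)C(C)C | intermediate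
13 | 4,4,4-trifluoro-1-[2-({4-(benzyloxy)-3-[5,7-bis(benzyloxy)-2-(4-benzyloxyphenyl)-4-oxo-4H-chromen-6-yl]phenyl}methoxy)-4,6-bis(triisopropylsilyloxy)phenyl]butane-1,3-dione | O=C(CC(=O)C(F)(F)F)c1c(OCc2ccc(OCc3ccccc3)c(-c3c(OCc4ccccc4)cc4oc(-c5ccc(OCc6ccccc6)cc5)cc(=O)c4c3OCc3ccccc3)c2)cc(O[Si](C(C)C)(C(C)C)C(C)C)cc1O[Si](C(C)C)(C(C)C)C(C)C | intermediate
14 | 2-diazo-1-[2-({4-(benzyloxy)-3-[5,7-bis(benzyloxy)-2-(4-benzyloxyphenyl)-4-oxo-4H-chromen-6-yl]phenyl}methoxy)-4,6-bis(triisopropylsilyloxy)phenyl]ethanone | [N-]=[N+]=CC(=O)c1c(OCc2ccc(OCc3ccccc3)c(-c3c(OCc4ccccc4)cc4oc(-c5ccc(OCc6ccccc6)cc5)cc(=O)c4c3OCc3ccccc3)c2)cc(O[Si](C(C)C)(C(C)C)C(C)C)cc1O[Si](C(C)C)(C(C)C)C(C)C | intermediate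
15 | (2S)-2-{4-(benzyloxy)-3-[5,7-bis(benzyloxy)-2-(4-benzyloxyphenyl)-4-oxo-4H-chromen-6-yl]phenyl}-5,7-bis(triisopropylsilyloxy)-2,3-dihydro-4H-chromen-4-one | O=C1C[C@@H](c2ccc(OCc3ccccc3)c(-c3c(OCc4ccccc4)cc4oc(-c5ccc(OCc6ccccc6)cc5)cc(=O)c4c3OCc3ccccc3)c2)Oc2cc(O[Si](C(C)C)(C(C)C)C(C)C)cc(O[Si](C(C)C)(C(C)C)C(C)C)c21 | intermediate
16 | (2S)-2-{4-(benzyloxy)-3-[5,7-bis(benzyloxy)-2-(4-benzyloxyphenyl)-4-oxo-4H-chromen-6-yl]phenyl}-5,7-dihydroxy-2,3-dihydro-4H-chromen-4-one | O=C1C[C@@H](c2ccc(OCc3ccccc3)c(-c3c(OCc4ccccc4)cc4oc(-c5ccc(OCc6ccccc6)cc5)cc(=O)c4c3OCc3ccccc3)c2)Oc2cc(O)cc(O)c21 | intermediate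
17 | (2S)-2-{4-hydroxy-3-[5,7-dihydroxy-2-(4-hydroxyphenyl)-4-oxo-4H-chromen-6-yl]phenyl}-5,7-dihydroxy-2,3-dihydro-4H-chromen-4-one | O=C1C[C@@H](c2ccc(O)c(-c3c(O)cc4oc(-c5ccc(O)cc5)cc(=O)c4c3O)c2)Oc2cc(O)cc(O)c21 | target

## Step count and least certain steps

Total step count: 13. Longest linear sequence: 10 steps (steps 1, 2, 3, 6, 7, 9, 10, 11, 12, 13, from 1 to 17).

**Step 11 (key step).** Two things are most likely to go wrong. The carbene may be captured by the lone pair of O1, and the resulting five-membered oxonium ylide would undergo a 1,2-shift of the benzylic group; the para-oxygen that activates the C–H bond also makes that group migrate easily. The two enantiotopic hydrogens may also be poorly differentiated, because a carbene stabilised by a single acceptor reacts through an early transition state. The fallback builds C2 by enantioselective conjugate arylation and sets out from 4 and 10.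
- From 4, Suzuki–Miyaura coupling with commercial [2-(benzyloxy)-5-chlorophenyl]boronic acid (Pd(OAc)2, SPhos, K3PO4; the iodide reacts, the chloride does not) would give 5,7-bis(benzyloxy)-6-[2-(benzyloxy)-5-chlorophenyl]-2-[4-(benzyloxy)phenyl]-4H-chromen-4-one F1.
- Borylation of the chloride (Pd(OAc)2, XPhos, B2(OH)4, KOAc, EtOH, 80 °C) would give {4-(benzyloxy)-3-[5,7-bis(benzyloxy)-2-(4-benzyloxyphenyl)-4-oxo-4H-chromen-6-yl]phenyl}boronic acid F2.
- From 10, bis-benzylation (BnBr, K2CO3, acetone) would give 1-[2,4-bis(benzyloxy)-6-hydroxyphenyl]ethanone F3.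
- Condensation with N,N-dimethylformamide dimethyl acetal would give (E)-1-[2,4-bis(benzyloxy)-6-hydroxyphenyl]-3-(dimethylamino)prop-2-en-1-one F4, and acid (HCl, CH2Cl2) would close it to 5,7-bis(benzyloxy)-4H-chromen-4-one F5.
- Rhodium-catalysed asymmetric 1,4-addition (Hayashi–Miyaura reaction) of F2 to F5, with [Rh(OH)(cod)]2 and an electron-poor atropisomeric bisphosphine in toluene–H2O at room temperature, ligand antipode chosen for 2S, would give (2S)-2-{4-(benzyloxy)-3-[5,7-bis(benzyloxy)-2-(4-benzyloxyphenyl)-4-oxo-4H-chromen-6-yl]phenyl}-5,7-bis(benzyloxy)-2,3-dihydro-4H-chromen-4-one F6. The flavone inside F2 is β,β-disubstituted and should not compete as an acceptor.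
- Hydrogenolysis of F6 (H2, 10% Pd/C) comes back to the route at 17.

**Step 10.** The most likely failures are incomplete trifluoroacetylation of an enolate that two ortho substituents twist out of conjugation, and migration of the ortho silyl group from the phenolic oxygen to the enolate oxygen if the enolate warms. The fallback avoids the enolate. It sets out from 12: condensation with tert-butoxybis(dimethylamino)methane (toluene, 80 °C) would give (E)-3-(dimethylamino)-1-[2-({4-(benzyloxy)-3-[5,7-bis(benzyloxy)-2-(4-benzyloxyphenyl)-4-oxo-4H-chromen-6-yl]phenyl}methoxy)-4,6-bis(triisopropylsilyloxy)phenyl]prop-2-en-1-one F7. Treatment with 4-acetamidobenzenesulfonyl azide in MeCN at room temperature (azide cycloaddition to the enamine double bond and fragmentation of the triazoline into diazoketone and N-sulfonylformamidine) comes back to the route at 14.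

**Step 9.** The most likely failure is slow displacement by a hydrogen-bonded ortho-acyl phenol, which would let the activated, electron-rich benzylic alcohol alkylate the reduced azodicarboxylate instead. The fallback separates activation from etherification. It sets out from 9: SOCl2 in CH2Cl2 at 0 °C would give 5,7-bis(benzyloxy)-6-[2-(benzyloxy)-5-(chloromethyl)phenyl]-2-[4-(benzyloxy)phenyl]-4H-chromen-4-one F8. Williamson alkylation of 11 with F8 (anhydrous K2CO3, Bu4NI cat., acetone, 50 °C) comes back to the route at 12.

**Step 6.** The most likely failure is slow transmetalation and reductive elimination at a palladium centre flanked by two ortho benzyloxy groups, which leaves time for protodeboronation of 7 and hydrodeiodination of 4. The fallback moves the coupling to the stage where one flanking group is still a small hydroxyl. It sets out from 3 and 7: coupling (Pd(OAc)2, SPhos, K3PO4, toluene–H2O) would give 4-(benzyloxy)-3-{7-(benzyloxy)-2-[4-(benzyloxy)phenyl]-5-hydroxy-4-oxo-4H-chromen-6-yl}benzaldehyde F9. Benzylation of the chelated phenol (BnBr, Cs2CO3, DMF, 60 °C) comes back to the route at 8, and step 3 is then not needed.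

**Step 13.** The most likely failure is over-reduction, that is saturation of the C2''=C3'' bond or hydrogenolytic opening of the benzylic C2–O1 bond before the hindered 5''-benzyl ether has gone. The fallback is non-reductive. It sets out from 16: BCl3 with pentamethylbenzene as cation scavenger in CH2Cl2 at −78 °C cleaves the four aryl benzyl ethers and comes back to the route at 17. It makes no compound that is not already listed (none F0).

## Further compounds

F1 | step 11 | 5,7-bis(benzyloxy)-6-[2-(benzyloxy)-5-chlorophenyl]-2-[4-(benzyloxy)phenyl]-4H-chromen-4-one | Clc1ccc(OCc2ccccc2)c(-c2c(OCc3ccccc3)cc3oc(-c4ccc(OCc5ccccc5)cc4)cc(=O)c3c2OCc2ccccc2)c1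
F2 | step 11 | {4-(benzyloxy)-3-[5,7-bis(benzyloxy)-2-(4-benzyloxyphenyl)-4-oxo-4H-chromen-6-yl]phenyl}boronic acid | OB(O)c1ccc(OCc2ccccc2)c(-c2c(OCc3ccccc3)cc3oc(-c4ccc(OCc5ccccc5)cc4)cc(=O)c3c2OCc2ccccc2)c1
F3 | step 11 | 1-[2,4-bis(benzyloxy)-6-hydroxyphenyl]ethanone | CC(=O)c1c(O)cc(OCc2ccccc2)cc1OCc1ccccc1
F4 | step 11 | (E)-1-[2,4-bis(benzyloxy)-6-hydroxyphenyl]-3-(dimethylamino)prop-2-en-1-one | CN(C)/C=C/C(=O)c1c(O)cc(OCc2ccccc2)cc1OCc1ccccc1
F5 | step 11 | 5,7-bis(benzyloxy)-4H-chromen-4-one | O=c1ccoc2cc(OCc3ccccc3)cc(OCc3ccccc3)c12
F6 | step 11 | (2S)-2-{4-(benzyloxy)-3-[5,7-bis(benzyloxy)-2-(4-benzyloxyphenyl)-4-oxo-4H-chromen-6-yl]phenyl}-5,7-bis(benzyloxy)-2,3-dihydro-4H-chromen-4-one | O=C1C[C@@H](c2ccc(OCc3ccccc3)c(-c3c(OCc4ccccc4)cc4oc(-c5ccc(OCc6ccccc6)cc5)cc(=O)c4c3OCc3ccccc3)c2)Oc2cc(OCc3ccccc3)cc(OCc3ccccc3)c21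
F7 | step 10 | (E)-3-(dimethylamino)-1-[2-({4-(benzyloxy)-3-[5,7-bis(benzyloxy)-2-(4-benzyloxyphenyl)-4-oxo-4H-chromen-6-yl]phenyl}methoxy)-4,6-bis(triisopropylsilyloxy)phenyl]prop-2-en-1-one | CN(C)/C=C/C(=O)c1c(OCc2ccc(OCc3ccccc3)c(-c3c(OCc4ccccc4)cc4oc(-c5ccc(OCc6ccccc6)cc5)cc(=O)c4c3OCc3ccccc3)c2)cc(O[Si](C(C)C)(C(C)C)C(C)C)cc1O[Si](C(C)C)(C(C)C)C(C)C
F8 | step 9 | 5,7-bis(benzyloxy)-6-[2-(benzyloxy)-5-(chloromethyl)phenyl]-2-[4-(benzyloxy)phenyl]-4H-chromen-4-one | ClCc1ccc(OCc2ccccc2)c(-c2c(OCc3ccccc3)cc3oc(-c4ccc(OCc5ccccc5)cc4)cc(=O)c3c2OCc2ccccc2)c1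
F9 | step 6 | 4-(benzyloxy)-3-{7-(benzyloxy)-2-[4-(benzyloxy)phenyl]-5-hydroxy-4-oxo-4H-chromen-6-yl}benzaldehyde | O=Cc1ccc(OCc2ccccc2)c(-c2c(OCc3ccccc3)cc3oc(-c4ccc(OCc5ccccc5)cc4)cc(=O)c3c2O)c1
F0 | step 13 | none | none
A1 | alternative 1 | 5,7-bis(benzyloxy)-2-[4-(benzyloxy)phenyl]-6-[2,2-bis(trimethylsilyloxy)ethenyl]-4H-chromen-4-one (bis(trimethylsilyl) ketene acetal) | C[Si](C)(C)OC(O[Si](C)(C)C)=Cc1c(OCc2ccccc2)cc2oc(-c3ccc(OCc4ccccc4)cc3)cc(=O)c2c1OCc1ccccc1
A2 | alternative 1 | methyl coumalate (methyl 2-oxo-2H-pyran-5-carboxylate) | COC(=O)C1=COC(=O)C=C1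
A3 | alternative 1 | methyl 4-hydroxy-3-[5,7-bis(benzyloxy)-2-(4-benzyloxyphenyl)-4-oxochromen-6-yl]benzoate | COC(=O)c1ccc(O)c(-c2c(OCc3ccccc3)cc3oc(-c4ccc(OCc5ccccc5)cc4)cc(=O)c3c2OCc2ccccc2)c1
A4 | alternative 2 | 6-[4-(benzyloxy)phenyl]-2-(2-diazoacetyl)-4H-pyran-4-one | [N-]=[N+]=CC(=O)c1cc(=O)cc(-c2ccc(OCc3ccccc3)cc2)o1
A5 | alternative 2 | {[2-(benzyloxy)-5-(1,3-dioxolan-2-yl)phenyl]ethynyloxy}triisopropylsilane | CC(C)[Si](OC#Cc1cc(C2OCCO2)ccc1OCc1ccccc1)(C(C)C)C(C)C
A6 | alternative 2 | 6-[2-(benzyloxy)-5-(1,3-dioxolan-2-yl)phenyl]-2-(4-benzyloxyphenyl)-5-hydroxy-7-(triisopropylsilyloxy)chromen-4-one | CC(C)[Si](Oc1cc2oc(-c3ccc(OCc4ccccc4)cc3)cc(=O)c2c(O)c1-c1cc(C2OCCO2)ccc1OCc1ccccc1)(C(C)C)C(C)C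
A7 | alternative 3 | tert-butyl 2-[2,4-bis(benzyloxy)-6-hydroxybenzoyl]-3-{4-(benzyloxy)-3-[5,7-bis(benzyloxy)-2-(4-benzyloxyphenyl)-4-oxo-4H-chromen-6-yl]phenyl}prop-2-enoate (alkene geometry not fixed) | CC(C)(C)OC(=O)C(=Cc1ccc(OCc2ccccc2)c(-c2c(OCc3ccccc3)cc3oc(-c4ccc(OCc5ccccc5)cc4)cc(=O)c3c2OCc2ccccc2)c1)C(=O)c1c(O)cc(OCc2ccccc2)cc1OCc1ccccc1
A8 | alternative 3 | tert-butyl (2S,3R)-trans-5,7-bis(benzyloxy)-2-{4-(benzyloxy)-3-[5,7-bis(benzyloxy)-2-(4-benzyloxyphenyl)-4-oxo-4H-chromen-6-yl]phenyl}-4-oxo-3,4-dihydro-2H-chromene-3-carboxylate | O=C1[C@H](C(=O)OC(C)(C)C)[C@@H](c2ccc(OCc3ccccc3)c(-c3c(OCc4ccccc4)cc4oc(-c5ccc(OCc6ccccc6)cc5)cc(=O)c4c3OCc3ccccc3)c2)Oc2cc(OCc3ccccc3)cc(OCc3ccccc3)c21
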